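Compound numbers used throughout: 1–4 (side-chain series), 5 (quinone), 6 and 7 (acylhydroquinones), 8 and 9 (quinones formed in the flask in the key step), 10–12 (flavanones), 13 (target).

## The problem

The target 13 is a flavanone: a chroman-4-one (rings A and C) carrying a 3,4-dimethoxyphenyl group (ring B) at C2. Ring A is a hexasubstituted benzene with five adjacent oxygens (O1 on C8a, a free hydroxyl on C8, methoxy groups on C7, C6 and C5) and the acyl carbon on C4a, so building it means telling near-equivalent oxygen positions apart. The one free phenol is at C8 and not at C5, the position that hydrogen bonding to the C4 carbonyl would expose in any selective demethylation. C2 is the only stereocenter (S); nothing else in the molecule can direct it, so it must be set by a reagent and then kept. It is fragile in both directions: base opens ring C by E1cB loss of the O1 phenoxide to an achiral 2'-hydroxychalcone, and acid can ionise the C2-O1 bond because the para-methoxy group of ring B stabilises the benzylic cation; an open-chain benzylic carbinol precursor ionises and dehydrates just as easily. Ring closures that make the O1-C2 bond therefore endanger the stereocenter in the very step that forms the ring. The enabling feature is that the oxygens on C5 and C8 are para to each other: ring A can pass through a 5,8-quinone in which C8a is beta to the C5 carbonyl and to the C4 ketone, so a C2 hydroxyl of fixed configuration can add there and form O1-C8a without any bond to C2 being touched. The same arrangement leaves the C5 hydroxyl chelated and the C8 hydroxyl free after closure, which lets the two be distinguished.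

## Retrosynthesis

**13 back to 10 (O-CH3 at C5, temporary benzyl at C8).** The last operations change functional groups only: 13 from benzyl ether 12, 12 from phenol 11, 11 from hydroquinone 10. Direct monomethylation of 10 would alkylate the free C8 hydroxyl, and permethylation followed by selective demethylation would uncover C5, so neither shortcut gives the right isomer. Blocking the free C8 hydroxyl (11), methylating the chelated C5 hydroxyl (12) and removing the benzyl group uses the built-in difference between the two phenols. Compound 10 is simpler because its two phenols are just the two ends of a hydroquinone. The forward steps must stay mild enough in base that ring C does not open.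

**10 back to 7 (O1-C8a).** This cut removes ring C and one of the five oxygens of ring A, and leads to the open-chain acylhydroquinone 7, whose carbinol carbon already has the S configuration. The neighbouring cut, O1-C2, would mean either a chalcone oxa-Michael closure, which creates C2 without control, or an SN2 closure at a para-methoxybenzylic carbinol, where ionisation competes with inversion. A C4-C4a acylation cut would need strong acid next to an ionisable benzylic ether. The forward reaction asks for oxidation of ring A of 7 to acylquinone 8 without touching ring B, addition of the hydroxyl to the CH carbon of 8, and return of any over-oxidised product quinone 9 to 10.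

**7 back to 4 and 5 (C4-C4a).** Cutting the aryl-acyl bond of 7 (via its silyl ether 6) gives aldehyde 4 and 2,3-dimethoxy-1,4-benzoquinone 5. Quinone 5 supplies all four oxygens of the precursor ring with both methoxy groups in place, and its two CH positions are equivalent, so acylation can give only one regioisomer. A Friedel-Crafts or Fries acylation of the hydroquinone would need Lewis acid that the benzylic silyl ether would not survive. An aryllithium addition would need both phenols protected and an extra oxidation; it is kept as the reserve. The forward photoacylation must take the formyl hydrogen of 4 and deliver hydroquinone 6 directly; desilylation to 7 must avoid elimination.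

**4 back to 1 (the C-H bond at the carbinol carbon).** Aldehyde 4 comes from silyl ether 3, 3 from hydroxy ester 2, and 2 from the purchasable keto ester 1 by addition of hydrogen to the ketone. This places the only stereocenter in the first step by a catalytic reaction. An acetate aldol on the corresponding aryl aldehyde would need an auxiliary or a less general catalyst and more steps. The forward sequence asks for face-selective hydrogenation, a silyl ether that survives hydride and light, and a half-reduction of the ester.

## Roads not taken

**Alternative 1:** The cut removes two bonds of ring B, C1'-C2' and C5'-C6', and leads to the terminal alkyne (2S)-8-(benzyloxy)-2-ethynyl-5,6,7-trimethoxychroman-4-one A2 and 2,3-dimethoxybuta-1,3-diene A3. A cobalt catalyst made from CoBr2(dppe), Zn and ZnI2 would join them in a formal [4+2] cycloaddition to the cyclohexa-1,4-diene (2S)-8-(benzyloxy)-2-(4,5-dimethoxycyclohexa-1,4-dien-1-yl)-5,6,7-trimethoxychroman-4-one A1. Dehydrogenation of A1 gives 12 and hydrogenolysis gives 13.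
- Merits: the cycloaddition is neutral and makes no bond to C2. The C8 oxygen carries its benzyl group from the start, so no phenol has to be differentiated on the finished flavanone, and no air-sensitive hydroquinone appears. In these respects it is better than the chosen plan.
- Weak points: it builds the one ring that can be bought and leaves both real problems inside A2. A2 still holds the complete penta-oxygenated ring A with its oxygens already differentiated, and the C2 stereocenter as a propargylic ether beta to a ketone, which has to come from an asymmetric alkynylation of a multi-step chromone. A1 is a bis(enol ether) that hydrolyses readily, and the oxidant needed to aromatise it can also dehydrogenate C2-C3 to the flavone.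
- Comparison: the sequence is clearly longer. Against its advantages, the chosen plan sets a ring A bought as quinone 5, a stereocenter from a hydrogenation, and about half the steps.

**Alternative 2:** The cut is the C4a-C5 bond and with it the whole of ring A, traced to dimethyl squarate A6 and the dihydropyran tert-butyl{[(2S,4S)-2-(3,4-dimethoxyphenyl)-3,4-dihydro-2H-pyran-4-yl]oxy}dimethylsilane A7 lithiated at C6. Their adduct, silylated on oxygen, is 4-[(2S,4S)-4-(tert-butyldimethylsilyloxy)-2-(3,4-dimethoxyphenyl)-3,4-dihydro-2H-pyran-6-yl]-2,3-dimethoxy-4-(trimethylsilyloxy)cyclobut-2-en-1-one A5. Heating A5 would open the four-membered ring to a dienylketene, which closes by 6π electrocyclisation onto C5 of the dihydropyran and tautomerises to (2S,4S)-4-(tert-butyldimethylsilyloxy)-2-(3,4-dimethoxyphenyl)-6,7-dimethoxy-8-(trimethylsilyloxy)chroman-5-ol A4.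
- Merits: all five oxygens of ring A are placed by construction, and C5 (free phenol) and C8 (silyl ether) emerge already differentiated. With C4 at the alcohol level the C5 phenol is not chelated and can be methylated without risk to C2. This is a real advantage over the chosen plan, which spends three steps on that differentiation and must methylate a chelated phenol on a base-sensitive flavanone.
- Weak points: A7 needs two stereocenters, one of which (C4) is later destroyed by oxidation to the ketone. Its C6 lithiation competes with metalation at the benzylic C2-H and on ring B. The thermolysis heats an allylic, benzylic ether, and the end game needs selective desilylations and a C4 oxidation.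
- Comparison: longer, and more stereocenters to make than the target contains. The chosen plan sets against it one catalytic stereocenter, no organolithium step, and the correct oxidation level at C4 throughout.

**Alternative 3:** The cut takes ring C apart at O1-C2 and C3-C4, giving 3-(benzyloxy)-2-hydroxy-4,5,6-trimethoxybenzaldehyde A9 and 3,4-dimethoxystyrene A10. Under a chiral BINOL-derived phosphoric acid, A9 and trimethyl orthoformate A12 would give the ortho-quinone methide 2-(benzyloxy)-3,4,5-trimethoxy-6-(methoxymethylidene)cyclohexa-2,4-dien-1-one A11. A11 adds A10 in a hetero-Diels-Alder reaction to (2S,4S)-8-(benzyloxy)-2-(3,4-dimethoxyphenyl)-4,5,6,7-tetramethoxychromane A8; C4 must then be taken from methyl ether to ketone and the benzyl group removed.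
- Merits: it is the most convergent of the four, forming two bonds, ring C and the C2 stereocenter in one catalytic step. The C8 oxygen is differentiated from the outset and no quinone chemistry is needed. In convergence and in the end game it is better than the chosen plan.
- Weak points: A9 is a hexasubstituted benzene, so the oxygen-differentiation problem is only moved upstream into a long arene synthesis. A11 bears four donor oxygens and a flanking methoxy group, which lowers its electrophilicity, while A10 oligomerises under acid, so rate and facial control are both uncertain. A8 has C4 at the wrong oxidation level, and converting a benzylic methyl ether to a ketone needs acid or an oxidant beside an ionisable C2-O1 bond; the C4 stereocenter is made only to be destroyed.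
- Comparison: the chosen plan sets against it a purchasable ring A precursor, a stereocenter from a well-established hydrogenation, and no redox correction at C4.

Key step: step 6

## Route

Assumption: ethyl 3-(3,4-dimethoxyphenyl)-3-oxopropanoate 1 and 2,3-dimethoxy-1,4-benzoquinone 5 are taken as purchasable.

Step 1
Reactants: 1 ethyl 3-(3,4-dimethoxyphenyl)-3-oxopropanoate
Product: 2 ethyl (3S)-3-(3,4-dimethoxyphenyl)-3-hydroxypropanoate
Conditions: RuCl2[(R)-BINAP] (1 mol%), H2 (50 atm), EtOH, 50 °C
Reagents that add atoms: none
Why: Noyori asymmetric hydrogenation of a beta-keto ester; the ester carbonyl chelates the divalent ruthenium hydride and the (R)-ligand delivers hydrogen to the same face as with alkyl beta-keto esters, which for an aryl ketone (aryl ranks above CH2CO2Et) is labelled S.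

Step 2
Reactants: 2 ethyl (3S)-3-(3,4-dimethoxyphenyl)-3-hydroxypropanoate
Product: 3 ethyl (3S)-3-[(tert-butyldimethylsilyl)oxy]-3-(3,4-dimethoxyphenyl)propanoate
Conditions: TBSCl, imidazole, DMF, rt
Reagents that add atoms: tert-butyldimethylsilyl chloride, CC(C)(C)[Si](C)(C)Cl
Why: Standard silylation of a secondary alcohol; the silyl ether blocks retro-aldol and dehydration pathways in the next two steps and does not affect the stereocenter.

Step 3
Reactants: 3 ethyl (3S)-3-[(tert-butyldimethylsilyl)oxy]-3-(3,4-dimethoxyphenyl)propanoate
Product: 4 (3S)-3-[(tert-butyldimethylsilyl)oxy]-3-(3,4-dimethoxyphenyl)propanal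
Conditions: i-Bu2AlH (1.1 equiv), CH2Cl2, −78 °C; MeOH, then aq. potassium sodium tartrate
Reagents that add atoms: none
Why: Partial reduction of an ester with DIBAL-H; at −78 °C the tetrahedral aluminium hemiacetal, stabilised by the beta-silyloxy oxygen, persists until work-up and releases the aldehyde, which is used without prolonged contact with silica.

Step 4
Reactants: 4 (3S)-3-[(tert-butyldimethylsilyl)oxy]-3-(3,4-dimethoxyphenyl)propanal, 5 2,3-dimethoxy-1,4-benzoquinone
Product: 6 (3S)-3-[(tert-butyldimethylsilyl)oxy]-1-(2,5-dihydroxy-3,4-dimethoxyphenyl)-3-(3,4-dimethoxyphenyl)propan-1-one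
Conditions: 5 (2 equiv), hν (visible light, 400–450 nm), degassed PhH, rt
Reagents that add atoms: none
Why: Photo-Friedel-Crafts acylation of a 1,4-benzoquinone: the excited quinone abstracts the formyl hydrogen, the acyl radical adds to a ring CH carbon of 5 and tautomerisation gives the acylhydroquinone. The two CH positions of 5 are equivalent, so one regioisomer results, and the stereocenter is not involved.

Step 5
Reactants: 6 (3S)-3-[(tert-butyldimethylsilyl)oxy]-1-(2,5-dihydroxy-3,4-dimethoxyphenyl)-3-(3,4-dimethoxyphenyl)propan-1-one
Product: 7 (3S)-1-(2,5-dihydroxy-3,4-dimethoxyphenyl)-3-(3,4-dimethoxyphenyl)-3-hydroxypropan-1-one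
Conditions: HF·pyridine, pyridine, THF, 0 °C to rt
Reagents that add atoms: none
Why: Fluoride cleavage of a secondary TBS ether; the pyridine buffer avoids both the basic fluoride that would cause beta-elimination or retro-aldol cleavage and the strong acid that would ionise the electron-rich benzylic carbinol.

Step 6
Reactants: 7 (3S)-1-(2,5-dihydroxy-3,4-dimethoxyphenyl)-3-(3,4-dimethoxyphenyl)-3-hydroxypropan-1-one
Product: 10 (2S)-2-(3,4-dimethoxyphenyl)-5,8-dihydroxy-6,7-dimethoxychroman-4-one, via acylquinone 8 (not isolated), via chromenetrione 9 (not isolated)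
Conditions: divided cell, reticulated vitreous carbon anode, Pt cathode, controlled potential on the first anodic wave of 7 (set by cyclic voltammetry), Bu4NBF4 (0.1 M), 2,6-lutidine (2.2 equiv), dry MeCN, 0 °C, 2.0–2.2 F/mol; then rt, 30 min; aq. Na2S2O4 work-up
Reagents that add atoms: none
Why: Proposed new method: two-electron, two-proton oxidation of the hydroquinone ring of 7 at carbon gives acylquinone 8, in which the unsubstituted ring carbon (the future C8a) is beta to both the ring carbonyl at C5 and the side-chain ketone C4; the secondary hydroxyl adds to it in a 6-endo-trig oxa-Michael closure that forms O1-C8a and ring C, and enol-to-phenol tautomerisation restores the aromatic hydroquinone 10. The closest known reaction type is the conjugate addition of external oxygen nucleophiles to anodically generated 2-acyl-1,4-benzoquinones, here made intramolecular. No stereocenter is created: the bond is made at an sp2 carbon and no bond to C2 is broken, so the S configuration from step 1 is carried through. Because 10 has one more oxygen donor than 7 it is the easier hydroquinone to oxidise, so part of it goes on to quinone 9 at the anode or by redox exchange with 8; the charge is therefore held near 2 F/mol, 9 and unreacted 7 are left to comproportionate, and the dithionite work-up returns the rest of 9 to 10. The step needs oxidation of ring A beside the 3,4-dimethoxyphenyl ring, which the much lower potential of a hydroquinone (lowered further by the lutidine proton acceptor) and potentiostatic control should secure. It also needs site selectivity in the addition, and the tether can reach only the doubly activated CH carbon through a six-membered transition state, the methoxy-bearing carbons being out of reach. 2,6-Lutidine takes up the acid that would otherwise ionise the benzylic carbinol and is too hindered to add to 8 itself.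

Step 7
Reactants: 10 (2S)-2-(3,4-dimethoxyphenyl)-5,8-dihydroxy-6,7-dimethoxychroman-4-one
Product: 11 (2S)-8-(benzyloxy)-2-(3,4-dimethoxyphenyl)-5-hydroxy-6,7-dimethoxychroman-4-one
Conditions: BnBr (1.1 equiv), K2CO3 (1.2 equiv), degassed DMF, 0 °C to rt, Ar
Reagents that add atoms: benzyl bromide, BrCc1ccccc1
Why: Williamson benzylation; the C5 hydroxyl is held in a hydrogen bond to the C4 carbonyl, so the free C8 phenoxide is alkylated selectively by one equivalent of bromide. Oxygen is excluded because the hydroquinone is air-sensitive in base, and the weak base and low temperature limit E1cB opening of ring C.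

Step 8
Reactants: 11 (2S)-8-(benzyloxy)-2-(3,4-dimethoxyphenyl)-5-hydroxy-6,7-dimethoxychroman-4-one
Product: 12 (2S)-8-(benzyloxy)-2-(3,4-dimethoxyphenyl)-5,6,7-trimethoxychroman-4-one
Conditions: MeI (excess), Ag2O, DMF, rt, dark
Reagents that add atoms: iodomethane, CI
Why: Purdie methylation with Ag2O and MeI, chosen for the chelated C5 phenol because the silver oxide is a weak, heterogeneous base that should methylate without opening ring C and racemising C2.

Step 9
Reactants: 12 (2S)-8-(benzyloxy)-2-(3,4-dimethoxyphenyl)-5,6,7-trimethoxychroman-4-one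
Product: 13 (2S)-2-(3,4-dimethoxyphenyl)-8-hydroxy-5,6,7-trimethoxychroman-4-one
Conditions: H2 (1 atm), 10% Pd/C, EtOAc, rt
Reagents that add atoms: none
Why: Hydrogenolysis of a benzyl aryl ether under neutral conditions; this ether cleaves much faster than the cyclic C2-O1 benzylic ether or the C4 ketone, so the reaction is stopped after one equivalent of hydrogen.

## Compound list

1 | ethyl 3-(3,4-dimethoxyphenyl)-3-oxopropanoate | CCOC(=O)CC(=O)c1ccc(OC)c(OC)c1 | starting material
2 | ethyl (3S)-3-(3,4-dimethoxyphenyl)-3-hydroxypropanoate | COc1ccc([C@@H](O)CC(=O)OCC)cc1OC | intermediate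
3 | ethyl (3S)-3-[(tert-butyldimethylsilyl)oxy]-3-(3,4-dimethoxyphenyl)propanoate | COc1ccc([C@@H](O[Si](C)(C)C(C)(C)C)CC(=O)OCC)cc1OC | intermediate
4 | (3S)-3-[(tert-butyldimethylsilyl)oxy]-3-(3,4-dimethoxyphenyl)propanal | COc1ccc([C@@H](O[Si](C)(C)C(C)(C)C)CC=O)cc1OC | intermediate
5 | 2,3-dimethoxy-1,4-benzoquinone | COC1=C(OC)C(=O)C=CC1=O | starting material
6 | (3S)-3-[(tert-butyldimethylsilyl)oxy]-1-(2,5-dihydroxy-3,4-dimethoxyphenyl)-3-(3,4-dimethoxyphenyl)propan-1-one | COc1ccc([C@@H](O[Si](C)(C)C(C)(C)C)CC(=O)c2cc(O)c(OC)c(OC)c2O)cc1OC | intermediate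
7 | (3S)-1-(2,5-dihydroxy-3,4-dimethoxyphenyl)-3-(3,4-dimethoxyphenyl)-3-hydroxypropan-1-one | COc1ccc([C@@H](O)CC(=O)c2cc(O)c(OC)c(OC)c2O)cc1OC | intermediate
8 | 2-[(3S)-3-(3,4-dimethoxyphenyl)-3-hydroxypropanoyl]-5,6-dimethoxycyclohexa-2,5-diene-1,4-dione | COc1ccc([C@@H](O)CC(=O)C2=CC(=O)C(OC)=C(OC)C2=O)cc1OC | intermediate
9 | (2S)-2-(3,4-dimethoxyphenyl)-6,7-dimethoxy-2,3-dihydro-4H-chromene-4,5,8-trione | COc1ccc([C@@H]2CC(=O)C3=C(O2)C(=O)C(OC)=C(OC)C3=O)cc1OC | intermediate
10 | (2S)-2-(3,4-dimethoxyphenyl)-5,8-dihydroxy-6,7-dimethoxychroman-4-one | COc1ccc([C@@H]2CC(=O)c3c(O)c(OC)c(OC)c(O)c3O2)cc1OC | intermediate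
11 | (2S)-8-(benzyloxy)-2-(3,4-dimethoxyphenyl)-5-hydroxy-6,7-dimethoxychroman-4-one | COc1ccc([C@@H]2CC(=O)c3c(O)c(OC)c(OC)c(OCc4ccccc4)c3O2)cc1OC | intermediate
12 | (2S)-8-(benzyloxy)-2-(3,4-dimethoxyphenyl)-5,6,7-trimethoxychroman-4-one | COc1ccc([C@@H]2CC(=O)c3c(OC)c(OC)c(OC)c(OCc4ccccc4)c3O2)cc1OC | intermediate
13 | (2S)-2-(3,4-dimethoxyphenyl)-8-hydroxy-5,6,7-trimethoxychroman-4-one | COc1ccc([C@@H]2CC(=O)c3c(c(O)c(OC)c(OC)c3OC)O2)cc1OC | target

## Step count and points of risk

Total: 9 steps. Longest linear sequence: 9 steps (1 to 13); quinone 5 is bought and enters at step 4.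

**Step 6 (key step, proposed new method).** Three processes may defeat it.
- Over-oxidation of the product hydroquinone, followed by base-induced tautomerisation of quinone 9 to the flavone oxidation level, would erase C2.
- Dehydration or retro-aldol cleavage of acylquinone 8 may outrun addition of the weakly nucleophilic secondary hydroxyl.
- Filming of the carbon anode may stop the electrolysis.

Fallback, by known reactions only, sets out from 5 and returns at 12; it gives up the oxidative closure and the side-chain series.
- Photoacylation of 5 with acetaldehyde gives 1-(2,5-dihydroxy-3,4-dimethoxyphenyl)ethan-1-one F1.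
- Anodic oxidation of F1 in MeCN containing allyl alcohol, the known intermolecular addition of an oxygen nucleophile to an electrogenerated acylquinone, followed by dithionite, gives 1-[2,5-dihydroxy-3,4-dimethoxy-6-(prop-2-en-1-yloxy)phenyl]ethan-1-one F2.
- Benzylation of the unchelated hydroxyl (BnBr, K2CO3) gives 1-[3-(benzyloxy)-6-hydroxy-4,5-dimethoxy-2-(prop-2-en-1-yloxy)phenyl]ethan-1-one F3.
- Methylation of the chelated hydroxyl (Me2SO4, K2CO3, refluxing acetone; no stereocenter is present) gives 1-[3-(benzyloxy)-4,5,6-trimethoxy-2-(prop-2-en-1-yloxy)phenyl]ethan-1-one F4.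
- Deallylation with Pd(PPh3)4 and morpholine gives 1-[3-(benzyloxy)-2-hydroxy-4,5,6-trimethoxyphenyl]ethan-1-one F5.
- Condensation with N,N-dimethylformamide dimethyl acetal and acid-induced ring closure gives 8-(benzyloxy)-5,6,7-trimethoxy-4H-chromen-4-one F6.
- Asymmetric conjugate addition of 3,4-dimethoxyphenylboronic acid under Pd(OCOCF3)2 and the enantiomer of the tert-butyl pyridine-oxazoline ligand that leads to the 2S product gives 12.

The stereocenter then rests on catalyst control, and the sequence is longer (seven steps from 5 to 12, eight to 13).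

**Step 4.** The excited quinone may be quenched by electron transfer from the dimethoxyarene of 4, or may abstract the benzylic hydrogen next to the silyl ether in place of the formyl hydrogen; O-acylation of the semiquinone is a further leak. Fallback by directed metalation, setting out from 4 and 5 and returning at 6:
- Reduction of 5 with Na2S2O4 gives 2,3-dimethoxybenzene-1,4-diol F7.
- MOMCl and i-Pr2NEt give 1,2-dimethoxy-3,6-bis(methoxymethoxy)benzene F8.
- ortho-Lithiation (n-BuLi, TMEDA, THF) and addition to 4 give (3S)-3-[(tert-butyldimethylsilyl)oxy]-1-[3,4-dimethoxy-2,5-bis(methoxymethoxy)phenyl]-3-(3,4-dimethoxyphenyl)propan-1-ol F9 as a mixture of C1 epimers.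
- Dess-Martin oxidation gives (3S)-3-[(tert-butyldimethylsilyl)oxy]-1-[3,4-dimethoxy-2,5-bis(methoxymethoxy)phenyl]-3-(3,4-dimethoxyphenyl)propan-1-one F10.
- Cleavage of the two aryl MOM ethers with TMSOTf and 2,2'-bipyridyl followed by water gives 6.

**Step 8.** Methylation of the hydrogen-bonded C5 phenol may stall, and forcing it invites E1cB opening of ring C with racemisation at C2. Fallback that removes the carbonyl for the duration, setting out from 11 and returning at 12:
- NaBH4 reduction gives (2S,4S)-8-(benzyloxy)-2-(3,4-dimethoxyphenyl)-6,7-dimethoxy-3,4-dihydro-2H-chromene-4,5-diol F11 (2,4-cis expected), in which the phenol is no longer chelated and ring opening is impossible.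
- MeI and K2CO3 give (2S,4S)-8-(benzyloxy)-2-(3,4-dimethoxyphenyl)-5,6,7-trimethoxy-3,4-dihydro-2H-chromen-4-ol F12.
- Dess-Martin oxidation of the benzylic alcohol gives 12.

**Step 1.** Aryl beta-keto esters are hydrogenated with lower enantioselectivity than alkyl ones, and the electron-rich benzylic alcohol may solvolyse in the slightly acidic alcoholic medium. Fallback by kinetic resolution, setting out from 1 and returning at 2:
- NaBH4 reduction gives racemic ethyl 3-(3,4-dimethoxyphenyl)-3-hydroxypropanoate F13.
- Acylation with vinyl acetate and Burkholderia cepacia lipase should, by Kazlauskas' rule, convert the R enantiomer into ethyl (3R)-3-(acetyloxy)-3-(3,4-dimethoxyphenyl)propanoate F14 and leave 2, which is separated by chromatography.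

## Further compounds

F1 | step 6 | 1-(2,5-dihydroxy-3,4-dimethoxyphenyl)ethan-1-one | CC(=O)c1cc(O)c(OC)c(OC)c1O
F2 | step 6 | 1-[2,5-dihydroxy-3,4-dimethoxy-6-(prop-2-en-1-yloxy)phenyl]ethan-1-one | CC(=O)c1c(O)c(OC)c(OC)c(O)c1OCC=C
F3 | step 6 | 1-[3-(benzyloxy)-6-hydroxy-4,5-dimethoxy-2-(prop-2-en-1-yloxy)phenyl]ethan-1-one | CC(=O)c1c(O)c(OC)c(OC)c(OCc2ccccc2)c1OCC=C
F4 | step 6 | 1-[3-(benzyloxy)-4,5,6-trimethoxy-2-(prop-2-en-1-yloxy)phenyl]ethan-1-one | CC(=O)c1c(OC)c(OC)c(OC)c(OCc2ccccc2)c1OCC=C
F5 | step 6 | 1-[3-(benzyloxy)-2-hydroxy-4,5,6-trimethoxyphenyl]ethan-1-one | CC(=O)c1c(OC)c(OC)c(OC)c(OCc2ccccc2)c1O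
F6 | step 6 | 8-(benzyloxy)-5,6,7-trimethoxy-4H-chromen-4-one | O=c1ccoc2c(OCc3ccccc3)c(OC)c(OC)c(OC)c12
F7 | step 4 | 2,3-dimethoxybenzene-1,4-diol | COc1c(O)ccc(O)c1OC
F8 | step 4 | 1,2-dimethoxy-3,6-bis(methoxymethoxy)benzene | COCOc1ccc(OCOC)c(OC)c1OC
F9 | step 4 | (3S)-3-[(tert-butyldimethylsilyl)oxy]-1-[3,4-dimethoxy-2,5-bis(methoxymethoxy)phenyl]-3-(3,4-dimethoxyphenyl)propan-1-ol (C1 epimers) | COc1ccc([C@@H](O[Si](C)(C)C(C)(C)C)CC(O)c2cc(OCOC)c(OC)c(OC)c2OCOC)cc1OC
F10 | step 4 | (3S)-3-[(tert-butyldimethylsilyl)oxy]-1-[3,4-dimethoxy-2,5-bis(methoxymethoxy)phenyl]-3-(3,4-dimethoxyphenyl)propan-1-one | COc1ccc([C@@H](O[Si](C)(C)C(C)(C)C)CC(=O)c2cc(OCOC)c(OC)c(OC)c2OCOC)cc1OC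
F11 | step 8 | (2S,4S)-8-(benzyloxy)-2-(3,4-dimethoxyphenyl)-6,7-dimethoxy-3,4-dihydro-2H-chromene-4,5-diol | COc1ccc([C@@H]2C[C@H](O)c3c(O)c(OC)c(OC)c(OCc4ccccc4)c3O2)cc1OC
F12 | step 8 | (2S,4S)-8-(benzyloxy)-2-(3,4-dimethoxyphenyl)-5,6,7-trimethoxy-3,4-dihydro-2H-chromen-4-ol | COc1ccc([C@@H]2C[C@H](O)c3c(OC)c(OC)c(OC)c(OCc4ccccc4)c3O2)cc1OC
F13 | step 1 | ethyl 3-(3,4-dimethoxyphenyl)-3-hydroxypropanoate (racemic) | CCOC(=O)CC(O)c1ccc(OC)c(OC)c1
F14 | step 1 | ethyl (3R)-3-(acetyloxy)-3-(3,4-dimethoxyphenyl)propanoate | COc1ccc([C@H](OC(C)=O)CC(=O)OCC)cc1OC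
A1 | alternative 1 | (2S)-8-(benzyloxy)-2-(4,5-dimethoxycyclohexa-1,4-dien-1-yl)-5,6,7-trimethoxychroman-4-one | COC1=C(OC)CC([C@@H]2CC(=O)c3c(c(OCc4ccccc4)c(OC)c(OC)c3OC)O2)=CC1
A2 | alternative 1 | (2S)-8-(benzyloxy)-2-ethynyl-5,6,7-trimethoxychroman-4-one | C#C[C@@H]1CC(=O)c2c(c(OCc3ccccc3)c(OC)c(OC)c2OC)O1
A3 | alternative 1 | 2,3-dimethoxybuta-1,3-diene | C=C(OC)C(=C)OC
A4 | alternative 2 | (2S,4S)-4-(tert-butyldimethylsilyloxy)-2-(3,4-dimethoxyphenyl)-6,7-dimethoxy-8-(trimethylsilyloxy)chroman-5-ol | COc1ccc([C@@H]2C[C@H](O[Si](C)(C)C(C)(C)C)c3c(O)c(OC)c(OC)c(O[Si](C)(C)C)c3O2)cc1OC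
A5 | alternative 2 | 4-[(2S,4S)-4-(tert-butyldimethylsilyloxy)-2-(3,4-dimethoxyphenyl)-3,4-dihydro-2H-pyran-6-yl]-2,3-dimethoxy-4-(trimethylsilyloxy)cyclobut-2-en-1-one | COc1ccc([C@@H]2C[C@H](O[Si](C)(C)C(C)(C)C)C=C(C3(O[Si](C)(C)C)C(OC)=C(OC)C3=O)O2)cc1OC
A6 | alternative 2 | 3,4-dimethoxycyclobut-3-ene-1,2-dione (dimethyl squarate) | COC1=C(OC)C(=O)C1=O
A7 | alternative 2 | tert-butyl{[(2S,4S)-2-(3,4-dimethoxyphenyl)-3,4-dihydro-2H-pyran-4-yl]oxy}dimethylsilane | COc1ccc([C@@H]2C[C@H](O[Si](C)(C)C(C)(C)C)C=CO2)cc1OC
A8 | alternative 3 | (2S,4S)-8-(benzyloxy)-2-(3,4-dimethoxyphenyl)-4,5,6,7-tetramethoxychromane | COc1ccc([C@@H]2C[C@H](OC)c3c(OC)c(OC)c(OC)c(OCc4ccccc4)c3O2)cc1OC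
A9 | alternative 3 | 3-(benzyloxy)-2-hydroxy-4,5,6-trimethoxybenzaldehyde | O=Cc1c(O)c(OCc2ccccc2)c(OC)c(OC)c1OC
A10 | alternative 3 | 3,4-dimethoxystyrene | C=Cc1ccc(OC)c(OC)c1
A11 | alternative 3 | 2-(benzyloxy)-3,4,5-trimethoxy-6-(methoxymethylidene)cyclohexa-2,4-dien-1-one | COC=C1C(=O)C(OCc2ccccc2)=C(OC)C(OC)=C1OC
A12 | alternative 3 | trimethyl orthoformate | COC(OC)OC
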